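Everything rests on removing the two hydroxyls at C5 and C5'' of the two A rings, each peri to a pyranone carbonyl (C4=O, C4''=O). One ruthenium-catalysed, carbonyl-directed C–H oxygenation installs both oxygens at the end, since only these C–H bonds can close a five-membered Ru–O=C4–C4a–C5 chelate. The precursor is 5,5''-dideoxystephaflavone B. Its A rings are plain 7-methoxy rings, so neither the choice between C6 and C8 nor the sorting of OH from OMe has to be solved. The C6–C3'' axis has only three ortho groups and comes from Suzuki coupling of a flavone 6-boronate with a 3-iodoflavone. The 4'''-phenol is converted into its trifluoroacetate in the flask before oxidant is added.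

Key step: step 9

Numbering: unit 1 is the 6-linked 4'-methoxyflavone (C2–C8a, ring B C1'–C6'). Unit 2 is the 3-linked flavone (C2''–C8a'', ring B C1'''–C6''').
Assumption: the target SMILES carries no axial descriptor, so the hindered C6–C3'' axis is left uncontrolled and the material is made as the racemate.

Step 1
Reactants: 1 2'-hydroxy-4'-methoxyacetophenone
Product: 2 2'-hydroxy-5'-iodo-4'-methoxyacetophenone
Conditions: NIS (1.05 equiv), CF3CO2H (0.3 equiv), MeCN, 0 °C to rt
Reagents that add atoms: N-iodosuccinimide, O=C1CCC(=O)N1I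
Why: Electrophilic aromatic iodination with acid-activated NIS should go to C5', which is para to the hydroxyl and ortho to the methoxy group, because the only other activated position, C3', is wedged between the two oxygen substituents.

Step 2
Reactants: 2 2'-hydroxy-5'-iodo-4'-methoxyacetophenone; 3 4-methoxybenzaldehyde
Product: 4 (E)-1-(2-hydroxy-5-iodo-4-methoxyphenyl)-3-(4-methoxyphenyl)prop-2-en-1-one
Conditions: KOH (50 % aq., 5 equiv), EtOH, rt; then aq. HCl
Reagents that add atoms: none
Why: Claisen–Schmidt condensation of the methyl ketone enolate with a non-enolisable aldehyde, in which E1cB loss of water gives the thermodynamically favoured E enone and the aryl iodide is inert to aqueous base at room temperature.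

Step 3
Reactants: 4 (E)-1-(2-hydroxy-5-iodo-4-methoxyphenyl)-3-(4-methoxyphenyl)prop-2-en-1-one
Product: 5 6-iodo-7-methoxy-2-(4-methoxyphenyl)-4H-chromen-4-one
Conditions: I2 (10 mol %), DMSO, 130 °C
Reagents that add atoms: none
Why: Iodine/DMSO oxidative cyclisation of a 2'-hydroxychalcone (6-endo oxa-Michael closure followed by iodination–elimination, with DMSO re-oxidising HI) is the standard flavone synthesis and places the iodine at C6 and the methoxy group at C7 without ambiguity.

Step 4
Reactants: 5 6-iodo-7-methoxy-2-(4-methoxyphenyl)-4H-chromen-4-one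
Product: 6 7-methoxy-2-(4-methoxyphenyl)-6-(4,4,5,5-tetramethyl-1,3,2-dioxaborolan-2-yl)-4H-chromen-4-one
Conditions: B2pin2 (1.3 equiv), PdCl2(dppf) (5 mol %), KOAc (3 equiv), 1,4-dioxane, 90 °C
Reagents that add atoms: bis(pinacolato)diboron, CC1(C)OB(B2OC(C)(C)C(C)(C)O2)OC1(C)C
Why: Miyaura borylation, in which zerovalent palladium inserts into the C6–I bond and acetate-assisted transmetalation from B2pin2 delivers the boronate, tolerates the pyranone and one ortho methoxy group.

Step 5
Reactants: 7 2,4-dimethoxybenzoyl chloride; 8 1-(benzyloxy)-4-ethynylbenzene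
Product: 9 3-[4-(benzyloxy)phenyl]-1-(2,4-dimethoxyphenyl)prop-2-yn-1-one
Conditions: PdCl2(PPh3)2 (2 mol %), CuI (4 mol %), Et3N (2 equiv), THF, rt
Reagents that add atoms: none
Why: Acyl Sonogashira coupling of an aroyl chloride with a terminal alkyne runs at room temperature, is free of regiochemical issues and leaves the benzyl and methyl ethers untouched.

Step 6
Reactants: 9 3-[4-(benzyloxy)phenyl]-1-(2,4-dimethoxyphenyl)prop-2-yn-1-one
Product: 10 2-[4-(benzyloxy)phenyl]-3-iodo-7-methoxy-4H-chromen-4-one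
Conditions: ICl (1.5 equiv), CH2Cl2, −78 °C to rt
Reagents that add atoms: iodine monochloride, ClI
Why: Iodocyclisation of an ortho-methoxyaryl ynone, in which ICl activates the alkyne, the ortho methoxy oxygen attacks the aryl-stabilised β-carbon in 6-endo-dig mode and chloride removes the methyl group, so the pyranone ring and the C3''–I bond form together and the iodine can sit nowhere else.

Step 7
Reactants: 6 7-methoxy-2-(4-methoxyphenyl)-6-(4,4,5,5-tetramethyl-1,3,2-dioxaborolan-2-yl)-4H-chromen-4-one; 10 2-[4-(benzyloxy)phenyl]-3-iodo-7-methoxy-4H-chromen-4-one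
Product: 11 4'''-O-benzyl-5,5''-dideoxystephaflavone B, i.e. 2-[4-(benzyloxy)phenyl]-7-methoxy-3-[7-methoxy-2-(4-methoxyphenyl)-4-oxo-4H-chromen-6-yl]-4H-chromen-4-one
Conditions: Pd(OAc)2 (5 mol %), SPhos (10 mol %), K3PO4 (3 equiv), 1,4-dioxane/H2O (5:1), 90 °C
Reagents that add atoms: none
Why: Suzuki–Miyaura coupling, in which the vinylogous acyl iodide of a 3-iodoflavone adds readily to zerovalent palladium and, with C5 still unsubstituted, the new axis carries only three ortho substituents (C7-OMe, C2''-aryl, C4''=O), which lies within the scope of the bulky dialkylbiarylphosphine SPhos.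

Step 8
Reactants: 11 4'''-O-benzyl-5,5''-dideoxystephaflavone B
Product: 12 5,5''-dideoxystephaflavone B, i.e. 2-(4-hydroxyphenyl)-7-methoxy-3-[7-methoxy-2-(4-methoxyphenyl)-4-oxo-4H-chromen-6-yl]-4H-chromen-4-one
Conditions: H2 (1 atm), Pd/C (10 wt %), THF/MeOH, rt
Reagents that add atoms: none
Why: Catalytic hydrogenolysis of an aryl benzyl ether is routine on flavones, whose conjugated C2=C3 bonds (the one in unit 2 is tetrasubstituted) should resist reduction at one atmosphere and room temperature if hydrogen uptake is stopped after one equivalent.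

Step 9
Reactants: 12 5,5''-dideoxystephaflavone B
Product: 15 stephaflavone B, via mono(trifluoroacetate) 13 (not isolated), via tris(trifluoroacetate) 14 (not isolated)
Conditions: (CF3CO)2O/CF3CO2H (1:3), rt, 30 min; then [RuCl2(p-cymene)]2 (10 mol %), PhI(OCOCF3)2 (3 equiv, in portions), 80 °C; then concentrate, THF/H2O, rt
Reagents that add atoms: [bis(trifluoroacetoxy)iodo]benzene, O=C(OI(OC(=O)C(F)(F)F)c1ccccc1)C(F)(F)F (formally supplies both new oxygens); trifluoroacetic anhydride, O=C(OC(=O)C(F)(F)F)C(F)(F)F (its acyl group is held only by 13 and 14)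
Why: Ru(OCOCF3)2(p-cymene), formed from [RuCl2(p-cymene)]2 in trifluoroacetic acid, binds a pyranone carbonyl oxygen and cleaves the peri C–H bond by carboxylate-assisted metalation to a five-membered ruthenacycle (Ru–O=C4–C4a–C5, and likewise in unit 2), after which PhI(OCOCF3)2 raises it to tetravalent ruthenium and C–O reductive elimination releases the aryl trifluoroacetate and divalent ruthenium. This is the known ketone-directed, ruthenium-catalysed ortho C–H hydroxylation, already practised at C5 of chromones and flavones and used here twice in one molecule. No ring is closed and no stereocentre is formed. The step needs site selectivity over the electron-rich C8–H, C6''–H, C8''–H and ring B C–H bonds, and the substrate secures it because only C5 and C5'' lie within five-membered chelate reach, C4''=O can reach the same C5–H through a six-membered chelate while its other neighbour C7 is blocked by methoxy, and protonation of both pyranones in the acid medium damps undirected oxidation. A free para-substituted phenol would be dearomatised by the iodane, so it is converted into 13 before the oxidant enters, and each new oxygen stays an electron-poor trifluoroacetate until hydrolysis, which guards against quinone formation. C5''–H should react first and C5–H, flanked by the C6 aryl group, more slowly, hence the raised catalyst loading and the portionwise oxidant.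

Compound list
1 | 2'-hydroxy-4'-methoxyacetophenone | COc1ccc(C(C)=O)c(O)c1 | starting material
2 | 2'-hydroxy-5'-iodo-4'-methoxyacetophenone | COc1cc(O)c(C(C)=O)cc1I | intermediate
3 | 4-methoxybenzaldehyde | COc1ccc(C=O)cc1 | starting material
4 | (E)-1-(2-hydroxy-5-iodo-4-methoxyphenyl)-3-(4-methoxyphenyl)prop-2-en-1-one | COc1ccc(/C=C/C(=O)c2cc(I)c(OC)cc2O)cc1 | intermediate
5 | 6-iodo-7-methoxy-2-(4-methoxyphenyl)-4H-chromen-4-one | COc1ccc(-c2cc(=O)c3cc(I)c(OC)cc3o2)cc1 | intermediate
6 | 7-methoxy-2-(4-methoxyphenyl)-6-(4,4,5,5-tetramethyl-1,3,2-dioxaborolan-2-yl)-4H-chromen-4-one | COc1ccc(-c2cc(=O)c3cc(B4OC(C)(C)C(C)(C)O4)c(OC)cc3o2)cc1 | intermediate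
7 | 2,4-dimethoxybenzoyl chloride | COc1ccc(C(=O)Cl)c(OC)c1 | starting material
8 | 1-(benzyloxy)-4-ethynylbenzene | C#Cc1ccc(OCc2ccccc2)cc1 | starting material
9 | 3-[4-(benzyloxy)phenyl]-1-(2,4-dimethoxyphenyl)prop-2-yn-1-one | COc1ccc(C(=O)C#Cc2ccc(OCc3ccccc3)cc2)c(OC)c1 | intermediate
10 | 2-[4-(benzyloxy)phenyl]-3-iodo-7-methoxy-4H-chromen-4-one | COc1ccc2c(c1)oc(-c1ccc(OCc3ccccc3)cc1)c(I)c2=O | intermediate
11 | 4'''-O-benzyl-5,5''-dideoxystephaflavone B | COc1ccc(-c2cc(=O)c3cc(-c4c(-c5ccc(OCc6ccccc6)cc5)oc5cc(OC)ccc5c4=O)c(OC)cc3o2)cc1 | intermediate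
12 | 5,5''-dideoxystephaflavone B | COc1ccc(-c2cc(=O)c3cc(-c4c(-c5ccc(O)cc5)oc5cc(OC)ccc5c4=O)c(OC)cc3o2)cc1 | intermediate
13 | 5,5''-dideoxystephaflavone B 4'''-O-trifluoroacetate (not isolated) | COc1ccc(-c2cc(=O)c3cc(-c4c(-c5ccc(OC(=O)C(F)(F)F)cc5)oc5cc(OC)ccc5c4=O)c(OC)cc3o2)cc1 | intermediate
14 | stephaflavone B 5,5'',4'''-tris(trifluoroacetate) (not isolated) | COc1ccc(-c2cc(=O)c3c(OC(=O)C(F)(F)F)c(-c4c(-c5ccc(OC(=O)C(F)(F)F)cc5)oc5cc(OC)cc(OC(=O)C(F)(F)F)c5c4=O)c(OC)cc3o2)cc1 | intermediate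
15 | stephaflavone B, 5-hydroxy-3-[5-hydroxy-7-methoxy-2-(4-methoxyphenyl)-4-oxo-4H-chromen-6-yl]-2-(4-hydroxyphenyl)-7-methoxy-4H-chromen-4-one | COc1ccc(-c2cc(=O)c3c(O)c(-c4c(-c5ccc(O)cc5)oc5cc(OC)cc(O)c5c4=O)c(OC)cc3o2)cc1 | target

Total step count: 9. Longest linear sequence: 7 (steps 1, 2, 3, 4, 7, 8, 9).

Steps most likely to fail

1. Step 9.
- **What may go wrong:** Metalation of the crowded C5–H next to the C6 aryl group may stall once C5'' has reacted. The two carbonyls may tie up the ruthenium in an unproductive chelate. Undirected oxidation of the methoxyarene rings by the iodane may outrun catalysis.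
- **Fallback:** The hindered oxygen is installed before the biaryl bond exists, so only the open C5''–H is left for the late stage. Setting out from 5, the same hydroxylation on the monomer ([RuCl2(p-cymene)]2, PhI(OCOCF3)2, CF3CO2H/(CF3CO)2O, 80 °C) meets a C5–H flanked only by iodine. It should give 6-iodo-7-methoxy-2-(4-methoxyphenyl)-4-oxo-4H-chromen-5-yl trifluoroacetate F1, which is hydrolysed in THF/H2O to 5-hydroxy-6-iodo-7-methoxy-2-(4-methoxyphenyl)-4H-chromen-4-one F2. Benzylation (BnBr, K2CO3, DMF, 70 °C) gives 5-(benzyloxy)-6-iodo-7-methoxy-2-(4-methoxyphenyl)-4H-chromen-4-one F3. Miyaura borylation as in step 4 gives 5-(benzyloxy)-7-methoxy-2-(4-methoxyphenyl)-6-(4,4,5,5-tetramethyl-1,3,2-dioxaborolan-2-yl)-4H-chromen-4-one F4. Suzuki coupling with 10 under the conditions of step 7 gives 5,4'''-di-O-benzyl-5''-deoxystephaflavone B F5. One hydrogenolysis (H2, Pd/C) removes both benzyl groups to give 5''-deoxystephaflavone B F6. Stirring in (CF3CO)2O/CF3CO2H gives 5''-deoxystephaflavone B 5,4'''-bis(trifluoroacetate) F7. A single ruthenium-catalysed hydroxylation at C5'' then rejoins the route at 14, which is hydrolysed to 15.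

2. Step 7.
- **What may go wrong:** Transmetalation at the tri-ortho-substituted axis may be slow, leaving time for protodeboronation of the electron-rich boronate and hydrodeiodination of the iodide. Hydroxide may also attack C2 and open a pyranone.
- **Fallback:** No cross-coupling is used at the axis, and unit 2 is instead built ring by ring on a C6 acetic acid side chain. Setting out from 5, palladium-catalysed coupling with the Reformatsky reagent BrZnCH2CO2tBu (Pd2(dba)3, XPhos, THF, 65 °C) gives tert-butyl [7-methoxy-2-(4-methoxyphenyl)-4-oxo-4H-chromen-6-yl]acetate F8. CF3CO2H in CH2Cl2 then gives [7-methoxy-2-(4-methoxyphenyl)-4-oxo-4H-chromen-6-yl]acetic acid F9. Friedel–Crafts acylation of 3-methoxyphenol in BF3·OEt2 at 85 °C is steered ortho to the hydroxyl by boron chelation of the product. It gives 6-[2-(2-hydroxy-4-methoxyphenyl)-2-oxoethyl]-7-methoxy-2-(4-methoxyphenyl)-4H-chromen-4-one F10. Treatment with 4-(benzyloxy)benzoyl chloride and K2CO3 in refluxing acetone gives 5-methoxy-2-{[7-methoxy-2-(4-methoxyphenyl)-4-oxo-4H-chromen-6-yl]acetyl}phenyl 4-(benzyloxy)benzoate F11. Baker–Venkataraman acyl transfer to the doubly activated methylene gives 1-[4-(benzyloxy)phenyl]-3-(2-hydroxy-4-methoxyphenyl)-2-[7-methoxy-2-(4-methoxyphenyl)-4-oxo-4H-chromen-6-yl]propane-1,3-dione F12. Cyclodehydration, completed with catalytic p-TsOH in toluene if needed, rejoins the route at 11.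

3. Step 6.
- **What may go wrong:** Ring iodination of the alkoxyarenes, plain addition of ICl across the alkyne or 5-exo closure may compete with the 6-endo iodocyclisation.
- **Fallback:** The flavone is made first and iodinated afterwards through its C3 anion. Setting out from 1, Claisen–Schmidt condensation with 4-(benzyloxy)benzaldehyde (KOH, EtOH, rt) gives (E)-3-[4-(benzyloxy)phenyl]-1-(2-hydroxy-4-methoxyphenyl)prop-2-en-1-one F13. I2 (cat.) in DMSO at 130 °C gives 2-[4-(benzyloxy)phenyl]-7-methoxy-4H-chromen-4-one F14. Deprotonation with LDA in THF at −78 °C gives 2-[4-(benzyloxy)phenyl]-3-lithio-7-methoxy-4H-chromen-4-one F15. Quenching with I2 rejoins the route at 10.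

Further compounds
F1 | step 9 | 6-iodo-7-methoxy-2-(4-methoxyphenyl)-4-oxo-4H-chromen-5-yl trifluoroacetate | COc1ccc(-c2cc(=O)c3c(OC(=O)C(F)(F)F)c(I)c(OC)cc3o2)cc1
F2 | step 9 | 5-hydroxy-6-iodo-7-methoxy-2-(4-methoxyphenyl)-4H-chromen-4-one | COc1ccc(-c2cc(=O)c3c(O)c(I)c(OC)cc3o2)cc1
F3 | step 9 | 5-(benzyloxy)-6-iodo-7-methoxy-2-(4-methoxyphenyl)-4H-chromen-4-one | COc1ccc(-c2cc(=O)c3c(OCc4ccccc4)c(I)c(OC)cc3o2)cc1
F4 | step 9 | 5-(benzyloxy)-7-methoxy-2-(4-methoxyphenyl)-6-(4,4,5,5-tetramethyl-1,3,2-dioxaborolan-2-yl)-4H-chromen-4-one | COc1ccc(-c2cc(=O)c3c(OCc4ccccc4)c(B4OC(C)(C)C(C)(C)O4)c(OC)cc3o2)cc1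
F5 | step 9 | 5,4'''-di-O-benzyl-5''-deoxystephaflavone B | COc1ccc(-c2cc(=O)c3c(OCc4ccccc4)c(-c4c(-c5ccc(OCc6ccccc6)cc5)oc5cc(OC)ccc5c4=O)c(OC)cc3o2)cc1
F6 | step 9 | 5''-deoxystephaflavone B | COc1ccc(-c2cc(=O)c3c(O)c(-c4c(-c5ccc(O)cc5)oc5cc(OC)ccc5c4=O)c(OC)cc3o2)cc1
F7 | step 9 | 5''-deoxystephaflavone B 5,4'''-bis(trifluoroacetate) | COc1ccc(-c2cc(=O)c3c(OC(=O)C(F)(F)F)c(-c4c(-c5ccc(OC(=O)C(F)(F)F)cc5)oc5cc(OC)ccc5c4=O)c(OC)cc3o2)cc1
F8 | step 7 | tert-butyl [7-methoxy-2-(4-methoxyphenyl)-4-oxo-4H-chromen-6-yl]acetate | COc1ccc(-c2cc(=O)c3cc(CC(=O)OC(C)(C)C)c(OC)cc3o2)cc1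
F9 | step 7 | [7-methoxy-2-(4-methoxyphenyl)-4-oxo-4H-chromen-6-yl]acetic acid | COc1ccc(-c2cc(=O)c3cc(CC(=O)O)c(OC)cc3o2)cc1
F10 | step 7 | 6-[2-(2-hydroxy-4-methoxyphenyl)-2-oxoethyl]-7-methoxy-2-(4-methoxyphenyl)-4H-chromen-4-one | COc1ccc(C(=O)Cc2cc3c(cc2OC)oc(-c2ccc(OC)cc2)cc3=O)c(O)c1
F11 | step 7 | 5-methoxy-2-{[7-methoxy-2-(4-methoxyphenyl)-4-oxo-4H-chromen-6-yl]acetyl}phenyl 4-(benzyloxy)benzoate | COc1ccc(C(=O)Cc2cc3c(cc2OC)oc(-c2ccc(OC)cc2)cc3=O)c(OC(=O)c2ccc(OCc3ccccc3)cc2)c1
F12 | step 7 | 1-[4-(benzyloxy)phenyl]-3-(2-hydroxy-4-methoxyphenyl)-2-[7-methoxy-2-(4-methoxyphenyl)-4-oxo-4H-chromen-6-yl]propane-1,3-dione (racemic, enolisable) | COc1ccc(C(=O)C(C(=O)c2ccc(OCc3ccccc3)cc2)c2cc3c(cc2OC)oc(-c2ccc(OC)cc2)cc3=O)c(O)c1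
F13 | step 6 | (E)-3-[4-(benzyloxy)phenyl]-1-(2-hydroxy-4-methoxyphenyl)prop-2-en-1-one | COc1ccc(C(=O)/C=C/c2ccc(OCc3ccccc3)cc2)c(O)c1
F14 | step 6 | 2-[4-(benzyloxy)phenyl]-7-methoxy-4H-chromen-4-one | COc1ccc2c(c1)oc(-c1ccc(OCc3ccccc3)cc1)cc2=O
F15 | step 6 | 2-[4-(benzyloxy)phenyl]-3-lithio-7-methoxy-4H-chromen-4-one | COc1ccc2c(c1)oc(-c1ccc(OCc3ccccc3)cc1)c([Li])c2=O
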